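The plan cuts ring C between C3 (the CH2) and C4 (the carbonyl carbon). C2 carries both O1 and ring B. At the alkene level, C2=C3 is therefore an achiral aryl 1-arylvinyl ether without allylic hydrogens, and C4 is a formyl group on ring A ortho to O1. An enantioselective rhodium-catalysed intramolecular hydroacylation adds the formyl C–H across C2=C3 in the 6-endo sense. In one atom-economical operation it forms C3–C4, closes the pyranone ring, creates the ketone and sets C2 under catalyst control. The precursor is an open, flat benzaldehyde enol ether made by Mitsunobu etherification and dehydrobromination. Chelation-directed cleavage of the C5 methyl ether finishes the synthesis.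

Key step: step 5

Numbering: flavanone numbering is used (O1, C2, C3, C4, C4a, C5 to C8, C8a). Ring A is the benzo ring, ring B the 3,4-dimethoxyphenyl group and ring C the pyranone.

Assumption: the ligand antipode that leads to (2S) cannot be predicted with certainty for this substrate class. The two antipodes of DTBM-SEGPHOS are equally available, and the one to use is chosen by trial.

Step 1
Reactants: 1 3,4,5-trimethoxyphenol
Product: 2 2-hydroxy-4,5,6-trimethoxybenzaldehyde
Conditions: MgCl2, Et3N, (CH2O)n, MeCN, reflux; then 1 M HCl
Reagents that add atoms: paraformaldehyde (as formaldehyde) C=O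
Why: Casnati–Skattebøl ortho-formylation: the magnesium phenoxide of 1 delivers formaldehyde to the ortho carbon and a second formaldehyde oxidises the benzylic alkoxide, and since both ortho positions are equivalent and the para position is blocked only 2 can form.

Step 2
Reactants: 3 2-bromo-1-(3,4-dimethoxyphenyl)ethan-1-one
Product: 4 rac-2-bromo-1-(3,4-dimethoxyphenyl)ethan-1-ol
Conditions: NaBH4, MeOH, 0 °C; sat. aq. NH4Cl
Reagents that add atoms: none
Why: Borohydride 1,2-reduction of an α-bromo ketone, kept cold and quenched near neutral pH so that the bromohydrin does not close to the epoxide; the racemate suffices because this carbon becomes sp2 in step 4.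

Step 3
Reactants: 2 2-hydroxy-4,5,6-trimethoxybenzaldehyde; 4 rac-2-bromo-1-(3,4-dimethoxyphenyl)ethan-1-ol
Product: 5 rac-2-[2-bromo-1-(3,4-dimethoxyphenyl)ethoxy]-4,5,6-trimethoxybenzaldehyde
Conditions: PPh3, DIAD, THF, 0 °C to rt
Reagents that add atoms: none
Why: Mitsunobu etherification: the acidic phenol 2, flanked on one side only, displaces the activated benzylic alcohol of 4 (the β-bromine disfavours ionisation and the aldehyde is inert), and the configuration of the new centre is irrelevant because step 4 erases it.

Step 4
Reactants: 5 rac-2-[2-bromo-1-(3,4-dimethoxyphenyl)ethoxy]-4,5,6-trimethoxybenzaldehyde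
Product: 6 2-{[1-(3,4-dimethoxyphenyl)ethenyl]oxy}-4,5,6-trimethoxybenzaldehyde
Conditions: KOtBu, THF, 0 °C to rt; pH 7 buffer; chromatography on Et3N-deactivated silica
Reagents that add atoms: none
Why: E2 dehydrobromination of a 2-bromoethyl aryl ether, the standard entry to aryl vinyl ethers: the benzylic C–H is the only β-hydrogen, the bulky base does not substitute the primary bromide, and the aldehyde has no α-hydrogen.

Step 5
Reactants: 6 2-{[1-(3,4-dimethoxyphenyl)ethenyl]oxy}-4,5,6-trimethoxybenzaldehyde
Product: 7 (2S)-2-(3,4-dimethoxyphenyl)-5,6,7-trimethoxychroman-4-one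
Conditions: [Rh(cod)Cl]2 (2.5 mol %), DTBM-SEGPHOS (5 mol %, whichever enantiomer gives the 2S ketone), Na[B(3,5-(CF3)2C6H3)4] (5 mol %), degassed dry 1,4-dioxane, 80–100 °C, Ar
Reagents that add atoms: none
Why: Proposed new method: the cationic monovalent rhodium bisphosphine complex adds oxidatively into the formyl C–H bond of 6, O1 and the C2=C3 π bond hold the resulting trivalent acyl rhodium hydride on the O1 side of ring A, the hydride migrates to C2 while rhodium takes the terminal carbon C3 (seven-membered acyl alkyl rhodacycle), and reductive elimination forms C3–C4 and returns the catalyst. The closest known reaction type is the endo- and enantioselective rhodium-catalysed intramolecular hydroacylation of 1,1-disubstituted alkenes in ortho-allylbenzaldehydes and in N-vinyl- and N-allylindole-2-carbaldehydes, which builds six-membered aryl ketones without a chelating auxiliary; an aryl 1-arylvinyl ether has not served as the alkene. Ring C, the only ring formed, closes in the 6-endo-trig mode, the acyl carbon ending on the unsubstituted alkene terminus. C2, the only new stereocentre, is fixed in the hydride migration, where the chiral pocket of the twofold-symmetric ligand with its bulky 3,5-di-tert-butyl-4-methoxyphenyl groups distinguishes the two alkene faces (ring B versus O1 as the flanking groups), so control comes from the catalyst alone. The step needs 6-endo over 5-exo closure, which is secured because the 5-exo path requires a tertiary alkyl rhodium and a quaternary carbon and runs against the polarity of the enol ether (C3 nucleophilic, C2 cation-stabilising), and it needs hydroacylation to outrun decarbonylation and a Lewis-acid Prins-type closure to a flavylium ion, which the short O1 tether, the electron-rich and weakly electrophilic aldehyde and the dry aprotic medium should secure. Because C2 bears only O1 and ring B, the alkene has no allylic hydrogen and cannot isomerise, which is the main side reaction of the allyl substrates.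

Step 6
Reactants: 7 (2S)-2-(3,4-dimethoxyphenyl)-5,6,7-trimethoxychroman-4-one
Product: 9 (2S)-2-(3,4-dimethoxyphenyl)-5-hydroxy-6,7-dimethoxychroman-4-one, via dichloroboron chelate 8 (not isolated)
Conditions: BCl3 (1.2 equiv, 1 M in CH2Cl2), CH2Cl2, −78 to 0 °C; then cold 1 M HCl
Reagents that add atoms: none
Why: Chelation-directed aryl methyl ether cleavage: BCl3 binds the C4 carbonyl and the peri C5 methoxy oxygen in a six-membered chelate so that chloride removes only that methyl group, and the base-free medium at low temperature should leave no path (enolisation and retro-oxa-Michael opening of ring C) by which C2 could epimerise.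

Compound list
1 | 3,4,5-trimethoxyphenol | COc1cc(O)cc(OC)c1OC | starting material
2 | 2-hydroxy-4,5,6-trimethoxybenzaldehyde | O=Cc1c(O)cc(OC)c(OC)c1OC | intermediate
3 | 2-bromo-1-(3,4-dimethoxyphenyl)ethan-1-one | COc1ccc(C(=O)CBr)cc1OC | starting material
4 | rac-2-bromo-1-(3,4-dimethoxyphenyl)ethan-1-ol | COc1ccc(C(O)CBr)cc1OC | intermediate
5 | rac-2-[2-bromo-1-(3,4-dimethoxyphenyl)ethoxy]-4,5,6-trimethoxybenzaldehyde | COc1ccc(C(CBr)Oc2cc(OC)c(OC)c(OC)c2C=O)cc1OC | intermediate
6 | 2-{[1-(3,4-dimethoxyphenyl)ethenyl]oxy}-4,5,6-trimethoxybenzaldehyde | COc1ccc(C(=C)Oc2cc(OC)c(OC)c(OC)c2C=O)cc1OC | intermediate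
7 | (2S)-2-(3,4-dimethoxyphenyl)-5,6,7-trimethoxychroman-4-one | COc1ccc([C@@H]2CC(=O)c3c(cc(OC)c(OC)c3OC)O2)cc1OC | intermediate
8 | dichloroboron chelate of the C5 phenolate of 9 (drawn without the dative O to B bond from the C4 carbonyl) | COc1ccc([C@@H]2CC(=O)c3c(cc(OC)c(OC)c3OB(Cl)Cl)O2)cc1OC | intermediate
9 | (2S)-2-(3,4-dimethoxyphenyl)-5-hydroxy-6,7-dimethoxychroman-4-one | COc1ccc([C@@H]2CC(=O)c3c(cc(OC)c(OC)c3O)O2)cc1OC | target

Total step count: 6. Longest linear sequence: 5 steps (1 to 2 to 5 to 6 to 7 to 9; step 2 is the side branch).

Steps most likely to fail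

**Step 5 (the labelled step).**
- What may go wrong:
  - The acyl rhodium hydride may lose CO.
  - The cationic metal may act as a Lewis acid and drive a Prins-type closure with dehydration.
  - The rhodacycle may expel the aryloxide.
  - The two alkene faces may be poorly distinguished.
- The fallback uses known chemistry, sets out from 6 and comes back at 7. The same C3–C4 bond is closed by a thiol-catalysed radical-chain hydroacylation (polarity-reversal catalysis; tert-dodecanethiol, 1,1'-azobis(cyclohexanecarbonitrile), toluene, reflux). The aroyl radical attacks the CH2 terminus in the 6-endo mode. The tertiary benzylic, oxygen-stabilised radical then takes hydrogen from the thiol. This should give racemic 2-(3,4-dimethoxyphenyl)-5,6,7-trimethoxychroman-4-one F1. Preparative chromatography on a cellulose tris(3,5-dimethylphenylcarbamate) phase then separates 7 from (2R)-2-(3,4-dimethoxyphenyl)-5,6,7-trimethoxychroman-4-one F2. Mild base returns F2 to F1 for another pass.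

**Step 6.**
- What may go wrong:
  - The Lewis acid may open ring C reversibly, by ionisation at C2 or by enolisation, and erode the configuration at C2.
  - A second ether cleavage may follow at C6.
- The fallback sets out from 2 and comes back at 9. It moves the ether cleavage ahead of the creation of the stereocentre.
  - AlCl3 in CH2Cl2, the known way to free both ortho oxygens of 2,6-dioxygenated benzaldehydes, should give 2,6-dihydroxy-3,4-dimethoxybenzaldehyde F3.
  - Mitsunobu reaction with 4 should go to the less hindered hydroxyl, which is flanked by C–H rather than by OMe. It should give rac-2-[2-bromo-1-(3,4-dimethoxyphenyl)ethoxy]-6-hydroxy-4,5-dimethoxybenzaldehyde F4.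
  - KOtBu (more than two equivalents) should give 2-{[1-(3,4-dimethoxyphenyl)ethenyl]oxy}-6-hydroxy-4,5-dimethoxybenzaldehyde F5.
  - The conditions of step 5 should turn F5 directly into 9. No reagent then touches the molecule after C2 is set. The hydrogen bond from the C5 hydroxyl to the aldehyde oxygen also turns the formyl C–H toward the enol ether.

**Step 4.**
- What may go wrong:
  - The base may attack the aldehyde.
  - The base may substitute the primary bromide.
  - The acid-sensitive enol ether may be lost on work-up and chromatography.
- The fallback sets out from 1 and comes back at 6. It builds the enol ether by ester methylenation and brings in the aldehyde last.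
  - NBS in CH2Cl2 at 0 °C should give 2-bromo-3,4,5-trimethoxyphenol F6.
  - 3,4-Dimethoxybenzoyl chloride, Et3N and DMAP should give 2-bromo-3,4,5-trimethoxyphenyl 3,4-dimethoxybenzoate F7.
  - The Tebbe reagent Cp2Ti(µ-CH2)(µ-Cl)AlMe2 (toluene/THF, pyridine, −40 °C to rt), known for turning aryl benzoates into 1-aryloxystyrenes, should give 2-bromo-1-{[1-(3,4-dimethoxyphenyl)ethenyl]oxy}-3,4,5-trimethoxybenzene F8.
  - Bromine–lithium exchange with n-BuLi in THF at −78 °C should outrun any addition to the styrene and give the aryllithium F9.
  - DMF followed by aqueous NH4Cl converts F9 into 6.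

Further compounds
F1 | step 5 | rac-2-(3,4-dimethoxyphenyl)-5,6,7-trimethoxychroman-4-one | COc1ccc(C2CC(=O)c3c(cc(OC)c(OC)c3OC)O2)cc1OC
F2 | step 5 | (2R)-2-(3,4-dimethoxyphenyl)-5,6,7-trimethoxychroman-4-one | COc1ccc([C@H]2CC(=O)c3c(cc(OC)c(OC)c3OC)O2)cc1OC
F3 | step 6 | 2,6-dihydroxy-3,4-dimethoxybenzaldehyde | O=Cc1c(O)cc(OC)c(OC)c1O
F4 | step 6 | rac-2-[2-bromo-1-(3,4-dimethoxyphenyl)ethoxy]-6-hydroxy-4,5-dimethoxybenzaldehyde | COc1ccc(C(CBr)Oc2cc(OC)c(OC)c(O)c2C=O)cc1OC
F5 | step 6 | 2-{[1-(3,4-dimethoxyphenyl)ethenyl]oxy}-6-hydroxy-4,5-dimethoxybenzaldehyde | COc1ccc(C(=C)Oc2cc(OC)c(OC)c(O)c2C=O)cc1OC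
F6 | step 4 | 2-bromo-3,4,5-trimethoxyphenol | COc1cc(O)c(Br)c(OC)c1OC
F7 | step 4 | 2-bromo-3,4,5-trimethoxyphenyl 3,4-dimethoxybenzoate | COc1ccc(C(=O)Oc2cc(OC)c(OC)c(OC)c2Br)cc1OC
F8 | step 4 | 2-bromo-1-{[1-(3,4-dimethoxyphenyl)ethenyl]oxy}-3,4,5-trimethoxybenzene | COc1ccc(C(=C)Oc2cc(OC)c(OC)c(OC)c2Br)cc1OC
F9 | step 4 | (2-{[1-(3,4-dimethoxyphenyl)ethenyl]oxy}-4,5,6-trimethoxyphenyl)lithium | COc1ccc(C(=C)Oc2cc(OC)c(OC)c(OC)c2[Li])cc1OC
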